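## The problem

Lehualide K (15) is a symmetric disulfide in which each sulfur ends an unbranched ten-carbon chain attached to C6 of a 3,4-dimethoxy-5-methyl-2H-pyran-2-one. There is no stereocentre, so the task is regiochemical: four different groups must be placed on the four substituted ring carbons, and the only geometric question arises in an open-chain alkene intermediate. The oxygen pattern is the delicate part, because methylation of a 4-hydroxy-2-pyranone is ambident and can also give the 2-methoxy-4-pyranone; a ring closure that already carries both methyl ethers is therefore preferable. The ring is a vinylogous carbonate that hydroxide, alkoxides, amines and thiolates can open or attack at C4. The disulfide is cleaved by reductants, carbanions and phosphines and binds to palladium, so sulfur should enter late and the S–S bond should be formed last under mild conditions. The chain itself is trivial, since a linear α,ω-dibromide supplies it together with the later site for sulfur. The feature that makes the key step possible is the unit O1–C6=C5: the O1–C6 bond and the C5 substituent lie on a double bond that can be traced back to an alkyne C5≡C6 bearing the chain, while C2, C3 and C4 with both methoxy groups correspond to a Z-configured 2,3-dimethoxyacrylate whose ester carbonyl oxygen becomes O1. Electrophilic activation of that alkyne closes the ring and leaves a handle on C5 in one operation.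

## Retrosynthesis

**S–S bond.** The S–S bond of 15 is cut in the polar sense, into a sulfur nucleophile, thiol 14, and a sulfur electrophile, the S-alkyl p-toluenethiosulfonate 13. Oxidative coupling of two thiol molecules would be one operation shorter. The polar coupling is preferred because it needs no oxidant, it consumes each thiolate as soon as it meets 13, and it cannot give a mixed product since both partners carry the same chain. The cut halves the molecule, and every earlier step is then run on a monomer. The forward reaction must free the thiol and join it to 13 without a nucleophile attacking the pyranone.

**C10'–S bonds.** Thiol 14 is released in the flask from thioacetate 12. Both 12 and 13 are traced to the single primary bromide 11 by cutting the C10'–S bond, so the route stays linear up to 11 and divides for one step only. Carrying a disulfide or a free thiol through the ring construction would expose it to an organolithium, an enolate, electrophilic iodine and palladium. Both forward reactions are SN2 displacements by soft, non-basic sulfur anions, which the ring should tolerate.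

**C5–CH3 bond.** The methyl group of 11 is cut back to the alkenyl iodide 9 and trimethylboroxine 10. A C5 halide is exactly what an electrophile-induced ring closure delivers, so this cut fits the next one; a methyl group cannot be placed on that carbon while it is still an alkyne carbon. The precursor has one carbon less and a regiodefined handle. The cross-coupling must prefer the sp2 C–I bond over the primary C–Br bond and must leave the lactone intact.

**O1–C6 and C5–I bonds (key cut).** Opening 9 between O1 and C6 and removing iodine from C5 gives the open-chain enynoate 8. This cut is preferred over a cut at the lactone C2–O1 bond or at C3–C4, because those lead to 4-hydroxypyranones that must be methylated afterwards with the ambident selectivity problem. Here both methoxy groups are in place before the ring exists. Precursor 8 is acyclic and has no stereocentre, only a defined alkene geometry. The forward reaction needs 6-endo closure by the ester carbonyl oxygen and loss of the ester methyl group.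

**C3–O–CH3 bond of the enol ether.** Removing the methyl group from the C3 oxygen of 8 gives the β-keto ester 7. Methylating here is a question of O against C and of alkene geometry on an open chain, not of α- against γ-pyrone, and a wrong geometric isomer of a push-pull alkene can be equilibrated. The forward step must methylate on oxygen and give, or allow equilibration to, the isomer with ester and alkyne cis.

**C2–C3 bond.** Keto ester 7 comes from the aldol adduct 6 by oxidation. Cutting C2–C3 of 6 gives the ynal 4 and methyl methoxyacetate 5. An aldol addition to an ynal followed by oxidation is chosen over a direct Claisen acylation with an ynoate, because enolates add in conjugate fashion to ynoates but cleanly 1,2 to ynals. The stereocentres of 6 are irrelevant.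

**Formyl–alkyne and alkyne–chain bonds.** Ynal 4 is the formylation product of the terminal alkyne 3. Alkyne 3 comes from 1,10-dibromodecane 1 and the lithium acetylide complex 2 by one SN2 alkylation, which leaves the second bromide as the later site for sulfur. Only mono-alkylation is required.

## Roads not taken

**Alternative 1:** Both lactone C2–O1 bonds are cut at once. The bis(4-hydroxypyranone) A1 is traced to an open-chain disulfide A2 that carries a 2-methoxy-4-methyl-3,5-dioxo ester at each end. In the forward step DBU enolizes each C5 ketone and the enol oxygens add to the methyl esters, closing both rings.
- Merits: it follows polyketide logic, and ring closure of 3,5-dioxo esters is dependable. The C5 methyl and the C6 chain are part of the carbon skeleton, so no halogen or palladium is needed. Two-directional work forms two rings per operation.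
- Weak points: A2 has to be built by enolate acylations in the presence of a disulfide, which carbanions and thiolates cleave or scramble. Every reaction must succeed twice on one molecule, so incomplete conversion gives mixtures that are hard to separate. A1 still lacks the C4 O-methyl groups, and the ambident methylation, run on two rings, can give up to three constitutional isomers.
- Comparison: in ring formation this road is as good as or better than the chosen one. The chosen plan sets against it an oxygen pattern fixed before ring closure and the absence of sulfur until the last three steps.

**Alternative 2:** The ring is cut at C3–C4. The precursor is the Z enol ester A4, in which a methoxyacetyl group sits on the enol oxygen and the sulfur is carried as an S-trityl group. In the forward step a lithium amide deprotonates the methoxyacetyl CH2, and the enolate attacks the neighbouring methyl ester in a Dieckmann-type closure to give the 4-hydroxypyranone A3.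
- Merits: the C5 methyl and the C6 chain are already part of the carbon skeleton of A4, so their placement is beyond doubt and no iodide or cross-coupling is needed. The trityl thioether survives strong base and can be oxidized directly to the disulfide at the end.
- Weak points: the closure needs the Z enol ester, and an enol ester is itself an acyl donor, so the amide base can cleave it or cause O-to-C acyl transfer. A3 has a free C4 hydroxyl group, so the ambident O-methylation returns, once per molecule, at a late stage.
- Comparison: this road is probably shorter than the chosen plan and avoids the 6-endo against 5-exo question. The chosen plan also depends on the geometry of an open-chain alkene, so it has no advantage there. What it sets against Alternative 2 is that both methyl ethers are installed before the ring closes, where the only competing outcomes are a C-methyl compound or a geometric isomer that can be equilibrated.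

**Alternative 3:** The two C8'–C9' bonds of the unsaturated analogue A5 are cut. In the forward step two molecules of the 6-(non-8-enyl)pyranone A6 undergo cross-metathesis with both allyl groups of diallyl disulfide A7 under the second-generation Grubbs catalyst.
- Merits: it is the most convergent plan, the S–S unit is bought intact, and no thiol is handled.
- Weak points: it does not solve the ring, because A6 still needs a pyranone synthesis of the kind discussed here. Allyl disulfides can bind and slow the ruthenium carbene, and double cross-metathesis competes with self-metathesis of A6 and with the mono-coupled product. A5 must then be saturated at two alkenes next to allylic C–S bonds and a disulfide: hydrogenation catalysts are poisoned and hydrogenolyse S–S and allyl–S bonds, so only diimide is realistic, and the ring double bonds must survive it.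
- Comparison: on paper this road is more convergent and has fewer sulfur steps. The chosen plan answers with a chain that is saturated from the start and a sulfur introduction made of substitution reactions only.

Key step: step 6

Remark: aldol adduct 6 is carried forward as the racemic mixture of both diastereomers, because steps 4 and 5 remove both of its stereocentres.

## Route

Step 1
Reactants: 1 1,10-dibromodecane; 2 lithium acetylide–ethylenediamine complex (LiC≡CH·H2NCH2CH2NH2)
Product: 3 12-bromododec-1-yne
Conditions: DMSO, 10 °C to rt; 1 in threefold excess, excess recovered
Reagents that add atoms: none
Why: SN2 alkylation of an acetylide by a primary bromide; DMSO makes the lithium acetylide reactive at room temperature, and the excess of dibromide keeps double alkylation to the diyne low.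

Step 2
Reactants: 3 12-bromododec-1-yne
Product: 4 13-bromotridec-2-ynal
Conditions: n-BuLi, THF, −78 °C; DMF, −78 to 0 °C; inverse quench into cold aq KH2PO4
Reagents that add atoms: N,N-dimethylformamide, CN(C)C=O
Why: Formylation of a lithium acetylide with DMF; deprotonation of the terminal alkyne at −78 °C is far faster than bromine–lithium exchange or substitution at the primary bromide. Pouring the hemiaminal alkoxide into phosphate buffer releases the ynal without conjugate addition of dimethylamine.

Step 3
Reactants: 5 methyl methoxyacetate; 4 13-bromotridec-2-ynal
Product: 6 methyl 15-bromo-3-hydroxy-2-methoxypentadec-4-ynoate (racemic mixture of both diastereomers)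
Conditions: LiN(iPr)2, THF, −78 °C; then 4, −78 °C; aq NH4Cl
Reagents that add atoms: none
Why: Aldol addition of the lithium enolate of an α-alkoxy ester to an aldehyde; ynals react by clean 1,2-addition at −78 °C. The two new stereocentres are left uncontrolled because steps 4 and 5 remove them.

Step 4
Reactants: 6 methyl 15-bromo-3-hydroxy-2-methoxypentadec-4-ynoate
Product: 7 methyl 15-bromo-2-methoxy-3-oxopentadec-4-ynoate
Conditions: Dess–Martin periodinane, CH2Cl2, 0 °C to rt; crude product used at once
Reagents that add atoms: none
Why: Dess–Martin oxidation of a secondary propargylic alcohol under neutral, non-aqueous conditions gives the β-keto ester without touching the alkyne or the bromide. The ynone with its doubly activated C2–H is sensitive to base and nucleophiles, so it is not stored.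

Step 5
Reactants: 7 methyl 15-bromo-2-methoxy-3-oxopentadec-4-ynoate
Product: 8 methyl (2Z)-15-bromo-2,3-dimethoxypentadec-2-en-4-ynoate (ester group and alkyne cis)
Conditions: Cs2CO3, Me2SO4, DMF, 0 °C
Reagents that add atoms: dimethyl sulfate, COS(=O)(=O)OC
Why: O-Alkylation of a β-keto ester enolate; the fully substituted, doubly stabilized carbon and the hard electrophile in DMF favour reaction at the ketone enolate oxygen. The weakly coordinating caesium ion in DMF disfavours the chelated U-shaped enolate, so the enolate oxygen lies anti to the ester and the new C3 methoxy group ends up trans to it, which is the Z isomer. This isomer is also expected to be the more stable form of the push-pull alkene.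

Step 6
Reactants: 8 methyl (2Z)-15-bromo-2,3-dimethoxypentadec-2-en-4-ynoate
Product: 9 6-(10-bromodecyl)-5-iodo-3,4-dimethoxy-2H-pyran-2-one
Conditions: ICl (1.2 equiv), CH2Cl2, −78 °C to rt, dark
Reagents that add atoms: iodine monochloride, ClI
Why: This is the iodolactonization of a (Z)-2-en-4-ynoate ester, the known electrophilic cyclization route to 5-iodo-2-pyranones. ICl forms an iodine-bridged cation on the alkyne C4≡C5 of 8, and the ester carbonyl oxygen, made more nucleophilic by the C3 methoxy group, opens it anti at the chain-bearing carbon. This is a 6-endo-dig closure that forms the O1–C6 bond and leaves iodine on ring C5. The resulting 2-methoxypyrylium ion is demethylated by chloride in an SN2 step at the methyl group, which releases chloromethane and the neutral lactone; no stereocentre is formed. The step needs 6-endo attack to beat 5-exo attack, which would give an iodoalkylidene butenolide, and it needs the alkyne, not the dimethoxyalkene, to take up the electrophile. The alkyl group on the distal alkyne carbon stabilizes positive charge there, and conjugation of the ester through C2=C3 makes that carbon the electrophilic end of the enyne. The ester also lowers the nucleophilicity of the tetrasubstituted alkene, and low temperature with exclusion of light suppresses addition of ICl across it. Only the Z isomer can close, which is why step 5 is run under non-chelating conditions.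

Step 7
Reactants: 9 6-(10-bromodecyl)-5-iodo-3,4-dimethoxy-2H-pyran-2-one; 10 trimethylboroxine
Product: 11 6-(10-bromodecyl)-3,4-dimethoxy-5-methyl-2H-pyran-2-one
Conditions: Pd(PPh3)4 (cat.), K2CO3, 1,4-dioxane, 90 °C
Reagents that add atoms: none
Why: Suzuki–Miyaura methylation of an alkenyl iodide with trimethylboroxine; the zerovalent palladium complex inserts into the sp2 C–I bond far faster than into the unactivated primary C–Br bond. Anhydrous K2CO3 in dioxane activates the boroxine without hydrolysing the lactone.

Step 8
Reactants: 11 6-(10-bromodecyl)-3,4-dimethoxy-5-methyl-2H-pyran-2-one
Product: 12 S-[10-(3,4-dimethoxy-5-methyl-2-oxo-2H-pyran-6-yl)decyl] ethanethioate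
Conditions: KSAc, DMF, rt; run on one half of the batch of 11
Reagents that add atoms: potassium thioacetate, CC(=O)[S-].[K+]
Why: SN2 displacement of a primary bromide by the soft, weakly basic thioacetate ion in DMF; the pyranone is inert to this nucleophile at room temperature.

Step 9
Reactants: 11 6-(10-bromodecyl)-3,4-dimethoxy-5-methyl-2H-pyran-2-one
Product: 13 S-[10-(3,4-dimethoxy-5-methyl-2-oxo-2H-pyran-6-yl)decyl] 4-methylbenzenesulfonothioate (the S-alkyl p-toluenethiosulfonate)
Conditions: 4-CH3C6H4SO2SK (1.2 equiv), DMF, rt to 40 °C; run on the other half of the batch of 11
Reagents that add atoms: potassium 4-methylbenzenethiosulfonate, Cc1ccc(S(=O)(=O)[S-])cc1.[K+]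
Why: SN2 displacement of the primary bromide by the terminal sulfur of the thiosulfonate anion, the standard preparation of S-alkyl arenethiosulfonates. The anion is soft and non-basic, so the pyranone is not touched.

Step 10
Reactants: 12 S-[10-(3,4-dimethoxy-5-methyl-2-oxo-2H-pyran-6-yl)decyl] ethanethioate; 13 S-[10-(3,4-dimethoxy-5-methyl-2-oxo-2H-pyran-6-yl)decyl] 4-methylbenzenesulfonothioate
Product: 15 lehualide K (6,6'-[disulfanediylbis(decane-10,1-diyl)]bis(3,4-dimethoxy-5-methyl-2H-pyran-2-one)), via free thiol 14 (not isolated)
Conditions: 12 (1.05 equiv), K2CO3 (1.1 equiv), degassed MeOH–THF, 0 °C, until 12 is consumed; then 13 (1.0 equiv) in THF, 0 °C; aq NH4Cl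
Reagents that add atoms: none
Why: Methanolysis of the thioester, which at 0 °C should be much faster than attack on the vinylogous carbonate, frees the thiolate of 14, and this attacks the sulfenyl sulfur of thiosulfonate 13 and expels p-toluenesulfinate (thiol–thiosulfonate exchange, a standard polar disulfide synthesis). Both partners carry the same chain, so only one disulfide can form, no oxidant is needed, and any thiol left over is converted by air into the same product on work-up.

## Compound list

1 | 1,10-dibromodecane | BrCCCCCCCCCCBr | starting material
2 | lithium acetylide–ethylenediamine complex | [Li]C#C.NCCN | starting material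
3 | 12-bromododec-1-yne | C#CCCCCCCCCCCBr | intermediate
4 | 13-bromotridec-2-ynal | O=CC#CCCCCCCCCCCBr | intermediate
5 | methyl methoxyacetate | COCC(=O)OC | starting material
6 | methyl 15-bromo-3-hydroxy-2-methoxypentadec-4-ynoate (racemic, both diastereomers) | COC(=O)C(OC)C(O)C#CCCCCCCCCCCBr | intermediate
7 | methyl 15-bromo-2-methoxy-3-oxopentadec-4-ynoate | COC(=O)C(OC)C(=O)C#CCCCCCCCCCCBr | intermediate
8 | methyl (2Z)-15-bromo-2,3-dimethoxypentadec-2-en-4-ynoate | COC(=O)/C(OC)=C(OC)\C#CCCCCCCCCCCBr | intermediate
9 | 6-(10-bromodecyl)-5-iodo-3,4-dimethoxy-2H-pyran-2-one | COc1c(OC)c(I)c(CCCCCCCCCCBr)oc1=O | intermediate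
10 | trimethylboroxine | CB1OB(C)OB(C)O1 | starting material
11 | 6-(10-bromodecyl)-3,4-dimethoxy-5-methyl-2H-pyran-2-one | COc1c(OC)c(C)c(CCCCCCCCCCBr)oc1=O | intermediate
12 | S-[10-(3,4-dimethoxy-5-methyl-2-oxo-2H-pyran-6-yl)decyl] ethanethioate | COc1c(OC)c(C)c(CCCCCCCCCCSC(C)=O)oc1=O | intermediate
13 | S-[10-(3,4-dimethoxy-5-methyl-2-oxo-2H-pyran-6-yl)decyl] 4-methylbenzenesulfonothioate | COc1c(OC)c(C)c(CCCCCCCCCCSS(=O)(=O)c2ccc(C)cc2)oc1=O | intermediate
14 | 3,4-dimethoxy-5-methyl-6-(10-sulfanyldecyl)-2H-pyran-2-one | COc1c(OC)c(C)c(CCCCCCCCCCS)oc1=O | intermediate (not isolated)
15 | lehualide K, 6,6'-[disulfanediylbis(decane-10,1-diyl)]bis(3,4-dimethoxy-5-methyl-2H-pyran-2-one) | COc1c(C)c(CCCCCCCCCCSSCCCCCCCCCCc2oc(=O)c(OC)c(OC)c2C)oc(=O)c1OC | target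

## Step count and risks

Total: 10 steps. Longest linear sequence: 9 steps (steps 1 to 8 and step 10, from 1 to 15); step 9 is a one-step branch from 11.

**Step 6 (key step).** The most likely failure is competing 5-exo-dig closure at the proximal alkyne carbon, or addition of ICl across the electron-rich dimethoxyalkene. The C2 methoxy group pushes electron density toward the distal alkyne carbon and so works against the polarization by the ester; the electronic bias for 6-endo attack may therefore be small. The fallback separates ring closure from iodination. It sets out from 8, which is saponified with LiOH in aqueous THF to (2Z)-15-bromo-2,3-dimethoxypentadec-2-en-4-ynoic acid F1. F1 is cyclized with catalytic ZnBr2 in THF, the known 6-endo-selective lactonization of (Z)-2-en-4-ynoic acids, to 6-(10-bromodecyl)-3,4-dimethoxy-2H-pyran-2-one F2. F2 is iodinated at its only free ring position, C5, with N-iodosuccinimide and catalytic trifluoroacetic acid in acetonitrile. The route is rejoined at 9.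

**Step 5.** Methylation may occur on carbon, or through the chelated enolate to give the geometric isomer that cannot cyclize. The fallback sets out from 7 and uses (CH3)3SiCHN2 in toluene–methanol. This reagent methylates only the acidic enol hydroxyl, so no C-methyl product can form, and it should give mainly the hydrogen-bond-derived isomer methyl (2E)-15-bromo-2,3-dimethoxypentadec-2-en-4-ynoate F3. F3 is then equilibrated as a push-pull alkene with catalytic iodine in CH2Cl2 under visible light to the isomer with ester and alkyne cis. The route is rejoined at 8.

**Step 7.** Slow transmetalation of the hindered C5–palladium intermediate may allow protodeiodination, and hot carbonate may degrade the lactone or the alkyl bromide. The fallback changes the transmetalating metal from boron to zinc: from 9, a Negishi coupling with MeZnCl and Pd(PPh3)4 in THF at room temperature, base-free and inert toward the primary bromide, gives 11 directly. This fallback makes no compound outside the list (F0).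

**Step 10.** The thiolate or methoxide may attack the pyranone, either by ring opening at C2 or by substitution of the C4 methoxy group, before the S–S bond has formed; methoxide may also consume part of the thiosulfonate. The fallback avoids any thiolate and sets out from 11. The bromide is displaced with Na2S2O3 in aqueous ethanol to the Bunte salt sodium S-[10-(3,4-dimethoxy-5-methyl-2-oxo-2H-pyran-6-yl)decyl] thiosulfate F4. F4 is oxidized with iodine in warm aqueous ethanol, the classical conversion of S-alkyl thiosulfates into disulfides under neutral to acidic conditions. The route is rejoined at 15.

## Further compounds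

F1 | step 6 | (2Z)-15-bromo-2,3-dimethoxypentadec-2-en-4-ynoic acid | OC(=O)/C(OC)=C(OC)\C#CCCCCCCCCCCBr
F2 | step 6 | 6-(10-bromodecyl)-3,4-dimethoxy-2H-pyran-2-one | COc1c(OC)cc(CCCCCCCCCCBr)oc1=O
F3 | step 5 | methyl (2E)-15-bromo-2,3-dimethoxypentadec-2-en-4-ynoate | COC(=O)/C(OC)=C(OC)/C#CCCCCCCCCCCBr
F0 | step 7 | none | none
F4 | step 10 | sodium S-[10-(3,4-dimethoxy-5-methyl-2-oxo-2H-pyran-6-yl)decyl] thiosulfate | COc1c(OC)c(C)c(CCCCCCCCCCSS(=O)(=O)[O-])oc1=O.[Na+]
A1 | alternative 1 | 6,6'-[disulfanediylbis(decane-10,1-diyl)]bis(4-hydroxy-3-methoxy-5-methyl-2H-pyran-2-one) | COc1c(O)c(C)c(CCCCCCCCCCSSCCCCCCCCCCc2oc(=O)c(OC)c(O)c2C)oc1=O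
A2 | alternative 1 | dimethyl 15,15'-disulfanediylbis(2-methoxy-4-methyl-3,5-dioxopentadecanoate) | COC(=O)C(OC)C(=O)C(C)C(=O)CCCCCCCCCCSSCCCCCCCCCCC(=O)C(C)C(=O)C(OC)C(=O)OC
A3 | alternative 2 | 4-hydroxy-3-methoxy-5-methyl-6-[10-(tritylsulfanyl)decyl]-2H-pyran-2-one | COc1c(O)c(C)c(CCCCCCCCCCSC(c2ccccc2)(c2ccccc2)c2ccccc2)oc1=O
A4 | alternative 2 | methyl (2Z)-3-[(methoxyacetyl)oxy]-2-methyl-13-(tritylsulfanyl)tridec-2-enoate | COCC(=O)O/C(CCCCCCCCCCSC(c1ccccc1)(c1ccccc1)c1ccccc1)=C(/C)C(=O)OC
A5 | alternative 3 | 6,6'-{disulfanediylbis[(8E)-dec-8-ene-10,1-diyl]}bis(3,4-dimethoxy-5-methyl-2H-pyran-2-one) | COc1c(C)c(CCCCCCC/C=C/CSSC/C=C/CCCCCCCc2oc(=O)c(OC)c(OC)c2C)oc(=O)c1OC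
A6 | alternative 3 | 3,4-dimethoxy-5-methyl-6-(non-8-en-1-yl)-2H-pyran-2-one | COc1c(OC)c(C)c(CCCCCCCC=C)oc1=O
A7 | alternative 3 | diallyl disulfide | C=CCSSCC=C
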